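**Strategy.** The chroman ring is disconnected at C4a–C4, leaving O1–C2 in place. O1 is the ring-A oxygen para to the C6 acyl carbon, so it is alkylated first as a 1,1-dimethylpropargyl ether; a gold(I)-catalysed 6-endo-dig hydroarylation then closes the pyran ring as a 2H-chromene in one operation. Because C5 and C7 carry identical oxygens, both ring-A carbons ortho to the ether are equivalent and only the linear chromene can form. The precursor is the 4'-O-(2-methylbut-3-yn-2-yl) ether of phloretin, carried with MOM ethers on the two hydroxyls flanking the ketone and a benzyl ether on ring B, so that the later ring-B O-alkylation meets a single free hydroxyl. Hydrogenation and an O-allyl/Claisen sequence finish ring B.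

Key step: step 4

Remark: the target has no stereocentre; it is achiral, so no step has to control configuration.

Remark: under base/copper O-alkylation the acidic hydroxyls next to the ketone would compete with the ring-B phenol. They are therefore masked as MOM ethers and the ring-B oxygen is brought in as a benzyl ether, which is why the skeleton is assembled from 2,4,6-trihydroxyacetophenone and not taken from unprotected phloretin.

**Step 1**
Reactants: 1 2,4,6-trihydroxyacetophenone; 2 3-chloro-3-methylbut-1-yne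
Product: 3 1-[2,6-dihydroxy-4-(2-methylbut-3-yn-2-yloxy)phenyl]ethan-1-one
Conditions: 1 (dried), 2 (1.1 equiv), DBU (1.2 equiv), CuCl2·2H2O (1 mol%), MeCN, 0 °C
Reagents that add atoms: 3-chloro-3-methylbut-1-yne (2), C#CC(C)(C)Cl
Why: Copper-catalysed propargylic etherification (a copper acetylide/allenylidene captured at the tertiary carbon by a phenoxide) should occur at O-4 only, because this hydroxyl, para to the acetyl group, is the most acidic and the only one not hydrogen-bonded to the carbonyl, so one equivalent of base generates its phenoxide alone.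

**Step 2**
Reactants: 3 1-[2,6-dihydroxy-4-(2-methylbut-3-yn-2-yloxy)phenyl]ethan-1-one; 4 chloromethyl methyl ether
Product: 6 1-[2,6-bis(methoxymethoxy)-4-(2-methylbut-3-yn-2-yloxy)phenyl]ethan-1-one, via mono-MOM ether 5 (not isolated)
Conditions: MOMCl (2.3 equiv), NaH (2.1 equiv), DMF, 0 °C to rt
Reagents that add atoms: chloromethyl methyl ether (4), COCCl
Why: Williamson-type O-alkylation of the two remaining phenoxides with the reactive α-chloro ether should give the bis-acetal, sodium hydride being needed for the hydrogen-bonded hydroxyl and being consumed by the two phenols before it can touch the alkyne C–H.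

**Step 3**
Reactants: 6 1-[2,6-bis(methoxymethoxy)-4-(2-methylbut-3-yn-2-yloxy)phenyl]ethan-1-one; 7 1-(benzyloxy)-4-(bromomethyl)benzene
Product: 9 3-[4-(benzyloxy)phenyl]-1-[2,6-bis(methoxymethoxy)-4-(2-methylbut-3-yn-2-yloxy)phenyl]propan-1-one, via lithium enolate 8 (not isolated)
Conditions: LiHMDS (1.05 equiv), THF, −78 °C; then 7, −78 to 0 °C
Reagents that add atoms: 1-(benzyloxy)-4-(bromomethyl)benzene (7), BrCc1ccc(OCc2ccccc2)cc1
Why: Enolate alkylation, in which the lithium enolate formed at the only enolisable position (the acetyl methyl) is benzylated in an SN2 reaction by the activated benzylic bromide, while the silylamide base is too weak to metalate the terminal alkyne once the far more acidic ketone is deprotonated.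

**Step 4**
Reactants: 9 3-[4-(benzyloxy)phenyl]-1-[2,6-bis(methoxymethoxy)-4-(2-methylbut-3-yn-2-yloxy)phenyl]propan-1-one
Product: 10 3-[4-(benzyloxy)phenyl]-1-[5,7-bis(methoxymethoxy)-2,2-dimethyl-2H-chromen-6-yl]propan-1-one
Conditions: [JohnPhosAu(MeCN)]SbF6 (2 mol%), CH2Cl2, rt
Reagents that add atoms: none
Why: Cationic gold(I) binds the terminal alkyne of 9 as a π-complex, the ring-A carbon ortho to the ether oxygen (C3'/C5', equivalent by symmetry) attacks the terminal alkyne carbon in a Friedel–Crafts sense, and rearomatisation followed by protodeauration of the vinyl-gold species releases chromene 10; the closest known reaction type is the gold(I)-catalysed intramolecular hydroarylation of aryl propargyl ethers to 2H-chromenes. The pyran ring closes in the 6-endo-dig mode, forming the C4a–C4 bond while the O1–C2 bond made in step 1 stays intact. No stereocentre is created. The step needs endo over exo closure and survival of the tertiary propargylic C–O bond: the terminal alkyne and the gem-dimethyl group favour the six-membered ring, and the two MOM groups twist the ketone out of the ring plane, so the arene stays electron-rich and the aryloxy group is a poorer leaving group than in the free 2,6-dihydroxy ketone. Because the ether oxygen is fixed as O1 the angular isomer is excluded, and the benzyl-protected ring B carries no alkyne and cannot interfere. The reaction should run at room temperature, well below the onset of the thermal propargyl Claisen pathway.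

**Step 5**
Reactants: 10 3-[4-(benzyloxy)phenyl]-1-[5,7-bis(methoxymethoxy)-2,2-dimethyl-2H-chromen-6-yl]propan-1-one
Product: 12 1-[5,7-bis(methoxymethoxy)-2,2-dimethyl-3,4-dihydro-2H-chromen-6-yl]-3-(4-hydroxyphenyl)propan-1-one, via chroman benzyl ether 11 (not isolated)
Conditions: H2 (1 atm), 10% Pd/C, EtOAc–EtOH, rt
Reagents that add atoms: none
Why: Heterogeneous catalytic hydrogenation should saturate the cis-disubstituted C3=C4 bond and hydrogenolyse the benzylic C–O bond of the ring-B ether in the same operation, while the MOM acetals and the hindered, electron-rich aryl ketone are inert at one atmosphere in a neutral solvent.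

**Step 6**
Reactants: 12 1-[5,7-bis(methoxymethoxy)-2,2-dimethyl-3,4-dihydro-2H-chromen-6-yl]-3-(4-hydroxyphenyl)propan-1-one; 2 3-chloro-3-methylbut-1-yne
Product: 13 1-[5,7-bis(methoxymethoxy)-2,2-dimethyl-3,4-dihydro-2H-chromen-6-yl]-3-[4-(2-methylbut-3-yn-2-yloxy)phenyl]propan-1-one
Conditions: 2 (1.5 equiv), DBU (1.6 equiv), CuCl2·2H2O (1 mol%), MeCN, 0 °C to rt
Reagents that add atoms: 3-chloro-3-methylbut-1-yne (2), C#CC(C)(C)Cl
Why: Copper-catalysed propargylic etherification now meets a single free hydroxyl, the ring-B phenol, so the tertiary ether can form only there.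

**Step 7**
Reactants: 13 1-[5,7-bis(methoxymethoxy)-2,2-dimethyl-3,4-dihydro-2H-chromen-6-yl]-3-[4-(2-methylbut-3-yn-2-yloxy)phenyl]propan-1-one
Product: 14 1-[5,7-bis(methoxymethoxy)-2,2-dimethyl-3,4-dihydro-2H-chromen-6-yl]-3-[4-(2-methylbut-3-en-2-yloxy)phenyl]propan-1-one
Conditions: H2 (1 atm), Lindlar catalyst, quinoline, EtOAc, rt
Reagents that add atoms: none
Why: Lindlar semi-hydrogenation, in which the lead- and quinoline-poisoned palladium catalyst adds one equivalent of hydrogen to the terminal alkyne and stops at the alkene, the molecule holding no other π-bond that this catalyst reduces.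

**Step 8**
Reactants: 14 1-[5,7-bis(methoxymethoxy)-2,2-dimethyl-3,4-dihydro-2H-chromen-6-yl]-3-[4-(2-methylbut-3-en-2-yloxy)phenyl]propan-1-one
Product: 16 1-[5,7-bis(methoxymethoxy)-2,2-dimethyl-3,4-dihydro-2H-chromen-6-yl]-3-[4-hydroxy-3-(3-methylbut-2-en-1-yl)phenyl]propan-1-one, via ortho-dienone 15 (not isolated)
Conditions: PhNEt2, 140 °C
Reagents that add atoms: none
Why: Aromatic Claisen rearrangement, a [3,3]-sigmatropic shift through a chair transition state that moves the allyl unit to an ortho carbon with allylic inversion and so turns the 1,1-dimethylallyl ether into the 3-methylbut-2-enyl (prenyl) group, the two ortho positions being equivalent and the dienone 15 rearomatising by tautomerisation, which also removes its transient stereocentre.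

**Step 9**
Reactants: 16 1-[5,7-bis(methoxymethoxy)-2,2-dimethyl-3,4-dihydro-2H-chromen-6-yl]-3-[4-hydroxy-3-(3-methylbut-2-en-1-yl)phenyl]propan-1-one
Product: 19 1-(5,7-dihydroxy-2,2-dimethyl-3,4-dihydro-2H-chromen-6-yl)-3-[4-hydroxy-3-(3-methylbut-2-en-1-yl)phenyl]propan-1-one, via 5-hydroxy 7-MOM ether 17 (not isolated), via 7-hydroxy 5-MOM ether 18 (not isolated)
Conditions: 3 M aq. HCl, MeOH, 40 °C
Reagents that add atoms: none
Why: Acid-catalysed acetal methanolysis (MOM cleavage) is fast for the two ethers next to the ketone because the carbonyl assists loss of the oxocarbenium fragment, so dilute acid at mild temperature should free both phenols without protonating the trisubstituted prenyl alkene or opening the chroman ether.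

**Compound list**

1 | 1-(2,4,6-trihydroxyphenyl)ethan-1-one (2,4,6-trihydroxyacetophenone) | CC(=O)c1c(O)cc(O)cc1O | starting material
2 | 3-chloro-3-methylbut-1-yne | C#CC(C)(C)Cl | starting material
3 | 1-[2,6-dihydroxy-4-(2-methylbut-3-yn-2-yloxy)phenyl]ethan-1-one | CC(=O)c1c(O)cc(OC(C)(C)C#C)cc1O | intermediate
4 | chloromethyl methyl ether | COCCl | starting material
5 | 1-[2-hydroxy-6-(methoxymethoxy)-4-(2-methylbut-3-yn-2-yloxy)phenyl]ethan-1-one | CC(=O)c1c(O)cc(OC(C)(C)C#C)cc1OCOC | intermediate (not isolated)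
6 | 1-[2,6-bis(methoxymethoxy)-4-(2-methylbut-3-yn-2-yloxy)phenyl]ethan-1-one | CC(=O)c1c(OCOC)cc(OC(C)(C)C#C)cc1OCOC | intermediate
7 | 1-(benzyloxy)-4-(bromomethyl)benzene | BrCc1ccc(OCc2ccccc2)cc1 | starting material
8 | lithium 1-[2,6-bis(methoxymethoxy)-4-(2-methylbut-3-yn-2-yloxy)phenyl]ethen-1-olate | [Li]OC(=C)c1c(OCOC)cc(OC(C)(C)C#C)cc1OCOC | intermediate (not isolated)
9 | 3-[4-(benzyloxy)phenyl]-1-[2,6-bis(methoxymethoxy)-4-(2-methylbut-3-yn-2-yloxy)phenyl]propan-1-one | C#CC(C)(C)Oc1cc(OCOC)c(C(=O)CCc2ccc(OCc3ccccc3)cc2)c(OCOC)c1 | intermediate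
10 | 3-[4-(benzyloxy)phenyl]-1-[5,7-bis(methoxymethoxy)-2,2-dimethyl-2H-chromen-6-yl]propan-1-one | O=C(CCc1ccc(OCc2ccccc2)cc1)c1c(OCOC)cc2c(c1OCOC)C=CC(C)(C)O2 | intermediate
11 | 3-[4-(benzyloxy)phenyl]-1-[5,7-bis(methoxymethoxy)-2,2-dimethyl-3,4-dihydro-2H-chromen-6-yl]propan-1-one | O=C(CCc1ccc(OCc2ccccc2)cc1)c1c(OCOC)cc2c(c1OCOC)CCC(C)(C)O2 | intermediate (not isolated)
12 | 1-[5,7-bis(methoxymethoxy)-2,2-dimethyl-3,4-dihydro-2H-chromen-6-yl]-3-(4-hydroxyphenyl)propan-1-one | O=C(CCc1ccc(O)cc1)c1c(OCOC)cc2c(c1OCOC)CCC(C)(C)O2 | intermediate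
13 | 1-[5,7-bis(methoxymethoxy)-2,2-dimethyl-3,4-dihydro-2H-chromen-6-yl]-3-[4-(2-methylbut-3-yn-2-yloxy)phenyl]propan-1-one | C#CC(C)(C)Oc1ccc(CCC(=O)c2c(OCOC)cc3c(c2OCOC)CCC(C)(C)O3)cc1 | intermediate
14 | 1-[5,7-bis(methoxymethoxy)-2,2-dimethyl-3,4-dihydro-2H-chromen-6-yl]-3-[4-(2-methylbut-3-en-2-yloxy)phenyl]propan-1-one | C=CC(C)(C)Oc1ccc(CCC(=O)c2c(OCOC)cc3c(c2OCOC)CCC(C)(C)O3)cc1 | intermediate
15 | 4-{3-[5,7-bis(methoxymethoxy)-2,2-dimethyl-3,4-dihydro-2H-chromen-6-yl]-3-oxopropyl}-6-(3-methylbut-2-en-1-yl)cyclohexa-2,4-dien-1-one (racemic) | CC(C)=CCC1C=C(CCC(=O)c2c(OCOC)cc3c(c2OCOC)CCC(C)(C)O3)C=CC1=O | intermediate (not isolated)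
16 | 1-[5,7-bis(methoxymethoxy)-2,2-dimethyl-3,4-dihydro-2H-chromen-6-yl]-3-[4-hydroxy-3-(3-methylbut-2-en-1-yl)phenyl]propan-1-one | CC(C)=CCc1cc(CCC(=O)c2c(OCOC)cc3c(c2OCOC)CCC(C)(C)O3)ccc1O | intermediate
17 | 1-[5-hydroxy-7-(methoxymethoxy)-2,2-dimethyl-3,4-dihydro-2H-chromen-6-yl]-3-[4-hydroxy-3-(3-methylbut-2-en-1-yl)phenyl]propan-1-one | CC(C)=CCc1cc(CCC(=O)c2c(OCOC)cc3c(c2O)CCC(C)(C)O3)ccc1O | intermediate (not isolated)
18 | 1-[7-hydroxy-5-(methoxymethoxy)-2,2-dimethyl-3,4-dihydro-2H-chromen-6-yl]-3-[4-hydroxy-3-(3-methylbut-2-en-1-yl)phenyl]propan-1-one | CC(C)=CCc1cc(CCC(=O)c2c(O)cc3c(c2OCOC)CCC(C)(C)O3)ccc1O | intermediate (not isolated)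
19 | 1-(5,7-dihydroxy-2,2-dimethyl-3,4-dihydro-2H-chromen-6-yl)-3-[4-hydroxy-3-(3-methylbut-2-en-1-yl)phenyl]propan-1-one | CC(C)=CCc1cc(CCC(=O)c2c(O)cc3c(c2O)CCC(C)(C)O3)ccc1O | target

**Step count**

Total step count: 9. Longest linear sequence: 9 steps (1 to 19).

**Steps most likely to fail**

1. Step 4 (key step). The process at risk is ionisation of the tertiary propargylic C–O bond under the Lewis-acidic catalyst, closure in the exo mode, or slow turnover through binding of gold to the acetal and ketone oxygens. Fallback, setting out from 9 and returning at 10: heating 9 in N,N-diethylaniline at about 180 °C should trigger the uncatalysed pericyclic sequence. An aromatic propargyl Claisen rearrangement and enolisation give the ortho-allenylphenol 3-[4-(benzyloxy)phenyl]-1-[4-hydroxy-2,6-bis(methoxymethoxy)-3-(3-methylbuta-1,2-dien-1-yl)phenyl]propan-1-one F1, which is not isolated. A 1,5-hydrogen shift and an oxa-6π electrocyclisation follow. The same C4a–C4 bond is formed, and since both ortho carbons are equivalent the only possible product is 10.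

2. Step 1. The process at risk is over-alkylation at a second hydroxyl, C-alkylation of the very electron-rich ring, or low conversion of the hindered electrophile. Fallback, setting out from 1 and returning at 6: the para hydroxyl is blocked first and the alkyne ether is made later on a mono-phenol.
   - Bulky silylation of 1 (TIPSCl, imidazole, DMF, 0 °C) should give 1-{2,6-dihydroxy-4-[tri(propan-2-yl)silyloxy]phenyl}ethan-1-one F2.
   - NaH/MOMCl should convert it into 1-{2,6-bis(methoxymethoxy)-4-[tri(propan-2-yl)silyloxy]phenyl}ethan-1-one F3.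
   - TBAF in THF should liberate 1-[4-hydroxy-2,6-bis(methoxymethoxy)phenyl]ethan-1-one F4.
   - F4 has a single free hydroxyl; the copper-catalysed etherification with 2 (DBU, CuCl2, MeCN) should then deliver 6.

3. Step 3. The process at risk is double benzylation through proton transfer from the product ketone to unreacted enolate, or loss of the reactive benzylic bromide. Fallback, setting out from 6 and returning at 9: a Claisen–Schmidt condensation of 6 with 4-(benzyloxy)benzaldehyde (KOH, EtOH, rt) should give the chalcone (E)-3-[4-(benzyloxy)phenyl]-1-[2,6-bis(methoxymethoxy)-4-(2-methylbut-3-yn-2-yloxy)phenyl]prop-2-en-1-one F5. Its conjugated C=C bond is then reduced with sodium dithionite (NaHCO3, toluene–water, phase-transfer catalyst, 80 °C), a conjugate reduction that leaves the terminal alkyne and the benzyl ether untouched, to give 9.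

**Further compounds**

F1 | step 4 | 3-[4-(benzyloxy)phenyl]-1-[4-hydroxy-2,6-bis(methoxymethoxy)-3-(3-methylbuta-1,2-dien-1-yl)phenyl]propan-1-one | CC(C)=C=Cc1c(O)cc(OCOC)c(C(=O)CCc2ccc(OCc3ccccc3)cc2)c1OCOC
F2 | step 1 | 1-{2,6-dihydroxy-4-[tri(propan-2-yl)silyloxy]phenyl}ethan-1-one | CC(=O)c1c(O)cc(O[Si](C(C)C)(C(C)C)C(C)C)cc1O
F3 | step 1 | 1-{2,6-bis(methoxymethoxy)-4-[tri(propan-2-yl)silyloxy]phenyl}ethan-1-one | CC(=O)c1c(OCOC)cc(O[Si](C(C)C)(C(C)C)C(C)C)cc1OCOC
F4 | step 1 | 1-[4-hydroxy-2,6-bis(methoxymethoxy)phenyl]ethan-1-one | CC(=O)c1c(OCOC)cc(O)cc1OCOC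
F5 | step 3 | (E)-3-[4-(benzyloxy)phenyl]-1-[2,6-bis(methoxymethoxy)-4-(2-methylbut-3-yn-2-yloxy)phenyl]prop-2-en-1-one | C#CC(C)(C)Oc1cc(OCOC)c(C(=O)/C=C/c2ccc(OCc3ccccc3)cc2)c(OCOC)c1
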